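## Retrosynthetic overview
1. Target ⇒ tris-secondary macrolactam. The three N–CH3 bonds are made last, in one reductive methylation.
2. Macrolactam ⇒ open-chain tetraamino ester. The amide bond N5–C6 closes the only ring (17-membered).
3. Tetraamino ester ⇒ spermine + methyl 3-oxotetradecanoate. The C8–N9 bond and the (R) centre are made together by direct asymmetric reductive amination.
4. Ring order: there is one ring, and it is closed in the second of three steps.

Assumption: the SMILES stereocentre reads as (R) (N > CH2C=O > undecyl > H; C8 in 1,5,9,13-tetraazacycloheptadecan-6-one numbering). The facial sense of the (R)-DM-SEGPHOS ruthenium catalyst is taken from its behaviour with β-keto esters and ammonium salts; if it proves reversed, the equally available (S)-ligand is used.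

## Route

Step 1
Reactants: 1 spermine; 2 methyl 3-oxotetradecanoate
Product: 4 methyl (3R)-3-[(3-{[4-({3-aminopropyl}amino)butyl]amino}propyl)amino]tetradecanoate, via (Z)-enamino ester 3 (not isolated)
Conditions: 1 (4 equiv), MeOH, 25 °C, 2 h; then AcOH (15 equiv), Ru(OAc)2[(R)-DM-SEGPHOS] (1 mol %; DM-SEGPHOS = 5,5'-bis[bis(3,5-dimethylphenyl)phosphino]-4,4'-bi-1,3-benzodioxole), H2 (30 bar), MeOH, 60 °C, 24 h; cold aq K2CO3/CHCl3 work-up (excess 1 stays in the water layer)
Reagents that add atoms: none
Why: Proposed new method: direct asymmetric reductive amination of a β-keto ester with an unprotected tetraamine as the nitrogen source; only a primary amino end can give the hydrogen-bonded, non-basic (Z)-enamino ester 3 (the secondary nitrogens give only crowded, reversible tertiary enamines, and the fourfold excess of 1 holds double condensation to about one eighth of 2), one AcOH per remaining basic nitrogen converts the polyamine into ammonium acetates that cannot chelate the divalent ruthenium centre and also protonates 3 at C2 to its iminium tautomer, and this ester-coordinated iminium takes hydride from the (R)-DM-SEGPHOS Ru–H on the Si face of C3, the face used in Noyori-type β-keto ester hydrogenation, which sets (R); the closest known reaction type is the Ru–diphosphine direct asymmetric reductive amination of β-keto esters and β-keto amides with ammonium salts (and hydrogenation of N-unprotected β-enamino esters), not yet shown for a primary alkylamine that carries further free amino groups.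

Step 2
Reactants: 4 methyl (3R)-3-[(3-{[4-({3-aminopropyl}amino)butyl]amino}propyl)amino]tetradecanoate
Product: 7 (8R)-8-undecyl-1,5,9,13-tetraazacycloheptadecan-6-one, via antimony triamide chelate 5 (not isolated), via methoxyantimony-bound lactam 6 (not isolated)
Conditions: Sb(OEt)3 (1.2 equiv), benzene (5 mM), reflux through 4 Å MS (Soxhlet), 16 h; then wet EtOH, filter
Reagents that add atoms: none
Why: Antimony-templated macrolactamisation (intramolecular ester aminolysis): the three ethoxides are exchanged for the three least hindered N–H groups, which ties the chain to one trivalent antimony atom (5) and holds the terminal Sb–NH next to the Lewis-acid-activated ester, so acyl transfer gives 6 and, after hydrolysis, the 17-membered secondary lactam rather than oligomers or the 8- and 13-membered tertiary lactams, with the stereocentre untouched.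

Step 3
Reactants: 7 (8R)-8-undecyl-1,5,9,13-tetraazacycloheptadecan-6-one
Product: 8 (8R)-1,9,13-trimethyl-8-undecyl-1,5,9,13-tetraazacycloheptadecan-6-one
Conditions: 37% aq HCHO (12 equiv), HCO2H, 80 °C, 6 h; aq NaOH, CH2Cl2
Reagents that add atoms: formaldehyde, C=O
Why: Eschweiler–Clarke reductive methylation: each secondary amine forms an iminium ion that formate reduces irreversibly with loss of CO2, methylene aminals between 1,3-related nitrogens are reversible in hot formic acid and drain to the N-methyl amines, tertiary amines cannot over-alkylate, the non-basic lactam N–H is left alone, and the acidic medium suppresses retro-Michael erosion at C8.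

## Compound list
1 | spermine (N,N'-bis(3-aminopropyl)butane-1,4-diamine) | NCCCNCCCCNCCCN | starting material
2 | methyl 3-oxotetradecanoate | CCCCCCCCCCCC(=O)CC(=O)OC | starting material
3 | methyl (2Z)-3-[(3-{[4-({3-aminopropyl}amino)butyl]amino}propyl)amino]tetradec-2-enoate | CCCCCCCCCCC/C(NCCCNCCCCNCCCN)=C/C(=O)OC | intermediate
4 | methyl (3R)-3-[(3-{[4-({3-aminopropyl}amino)butyl]amino}propyl)amino]tetradecanoate | CCCCCCCCCCC[C@@H](NCCCNCCCCNCCCN)CC(=O)OC | intermediate
5 | proposed antimony triamide chelate of 4 (one trivalent Sb bonded to both nitrogens flanking the butane unit and to the terminal NH; ester and C3–NH free; 3R) | CCCCCCCCCCC[C@@H](NCCCN1CCCCN2CCCN[Sb]12)CC(=O)OC | intermediate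
6 | proposed methoxyantimony-bound lactam (Sb(OMe) bridging N1 and N13 of the 17-membered lactam; 8R) | CCCCCCCCCCC[C@@H]1CC(=O)NCCCN2CCCCN(CCCN1)[Sb]2OC | intermediate
7 | (8R)-8-undecyl-1,5,9,13-tetraazacycloheptadecan-6-one | CCCCCCCCCCC[C@@H]1CC(=O)NCCCNCCCCNCCCN1 | intermediate
8 | (8R)-1,9,13-trimethyl-8-undecyl-1,5,9,13-tetraazacycloheptadecan-6-one (CNP0193618.1) | CCCCCCCCCCC[C@@H]1CC(=O)NCCCN(C)CCCCN(C)CCCN1C | target

## Count and risks
Total steps: 3. Longest linear sequence: 3.

**Step 1 (proposed new step; highest risk).**
- What may go wrong: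
  - The polyamine may still inhibit ruthenium.
  - The N-alkyl iminium may be reduced with lower ee than the N–H case.
  - β-Hydroxy ester or the double adduct may compete.
- Fallback (known chemistry only; sets out from 2, returns at 4). The centre is set with the established ammonium-salt reaction, and the chain is attached afterwards by Fukuyama sulfonamide alkylation.
  - 2 with NH4OAc, Ru(OAc)2[(R)-DM-SEGPHOS] and H2 in MeOH at 80 °C gives methyl (3R)-3-aminotetradecanoate F1.
  - 2-Nitrobenzenesulfonyl chloride with aq Na2CO3/CH2Cl2 gives the 2-nitrobenzenesulfonamide F2.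
  - 1,3-Dibromopropane (5 equiv) and K2CO3 in DMF give the N-(3-bromopropyl) sulfonamide F3.
  - Commercial tert-butyl (4-aminobutyl)[3-(tert-butoxycarbonylamino)propyl]carbamate (3 equiv) and K2CO3 in MeCN displace bromide to give the chain-extended sulfonamide F4.
  - PhSH/K2CO3 in DMF removes the sulfonyl group to give the bis-Boc tetraamino ester F5.
  - CF3CO2H/CH2Cl2 followed by basic work-up gives 4.

**Step 2.**
- What may go wrong:
  - Oligomers may form.
  - An inner nitrogen may be acylated.
  - Heating may cause partial retro-Michael racemisation.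
- Fallback (sets out from 4, returns at 8, bypassing 7). The inner nitrogens are made tertiary first, so that only one nitrogen can be acylated, and the ring is closed from an activated acid instead of on a metal template.
  - CF3CO2Et (1.0 equiv) in MeOH at −78 to 0 °C acylates only the primary amine, giving the terminal trifluoroacetamide F6.
  - Aq HCHO/HCO2H at 80 °C gives the tri-N-methyl trifluoroacetamide ester F7.
  - LiOH in aq MeOH cleaves both the ester and the trifluoroacetamide to give the tri-N-methyl amino acid F8.
  - Slow addition of F8 to pentafluorophenyl diphenylphosphinate and DIPEA in DMF (1 mM) closes the lactam directly to 8.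

**Step 3.**
- What may go wrong:
  - A persistent N1–CH2–N5 acyl aminal may form.
  - The hindered N9 may be N-formylated, leaving methylation incomplete.
- Fallback (sets out from 7, returns at 8). Acylation followed by chemoselective deoxygenation replaces iminium reduction.
  - Acetic formic anhydride in CH2Cl2 at 0 °C gives the 1,9,13-triformamide F9.
  - Zn(OAc)2 (10 mol %) and (EtO)3SiH in THF at 40 °C reduce the three tertiary formamides to N-methyl groups. The secondary lactam is inert to this catalyst, so the product is 8.

## Further compounds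
F1 | step 1 | methyl (3R)-3-aminotetradecanoate | CCCCCCCCCCC[C@@H](N)CC(=O)OC
F2 | step 1 | methyl (3R)-3-[(2-nitrophenyl)sulfonylamino]tetradecanoate | CCCCCCCCCCC[C@@H](NS(=O)(=O)c1ccccc1[N+](=O)[O-])CC(=O)OC
F3 | step 1 | methyl (3R)-3-[(3-bromopropyl)(2-nitrophenylsulfonyl)amino]tetradecanoate | CCCCCCCCCCC[C@@H](N(CCCBr)S(=O)(=O)c1ccccc1[N+](=O)[O-])CC(=O)OC
F4 | step 1 | methyl (3R)-3-[{3-[(4-{(tert-butoxycarbonyl)[3-(tert-butoxycarbonylamino)propyl]amino}butyl)amino]propyl}(2-nitrophenylsulfonyl)amino]tetradecanoate | CCCCCCCCCCC[C@@H](N(CCCNCCCCN(CCCNC(=O)OC(C)(C)C)C(=O)OC(C)(C)C)S(=O)(=O)c1ccccc1[N+](=O)[O-])CC(=O)OC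
F5 | step 1 | methyl (3R)-3-({3-[(4-{(tert-butoxycarbonyl)[3-(tert-butoxycarbonylamino)propyl]amino}butyl)amino]propyl}amino)tetradecanoate | CCCCCCCCCCC[C@@H](NCCCNCCCCN(CCCNC(=O)OC(C)(C)C)C(=O)OC(C)(C)C)CC(=O)OC
F6 | step 2 | methyl (3R)-3-{[3-({4-[(3-(trifluoroacetamido)propyl)amino]butyl}amino)propyl]amino}tetradecanoate | CCCCCCCCCCC[C@@H](NCCCNCCCCNCCCNC(=O)C(F)(F)F)CC(=O)OC
F7 | step 2 | methyl (3R)-3-{methyl[3-(methyl{4-[methyl(3-(trifluoroacetamido)propyl)amino]butyl}amino)propyl]amino}tetradecanoate | CCCCCCCCCCC[C@@H](N(C)CCCN(C)CCCCN(C)CCCNC(=O)C(F)(F)F)CC(=O)OC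
F8 | step 2 | (3R)-3-{[3-({4-[(3-aminopropyl)(methyl)amino]butyl}(methyl)amino)propyl](methyl)amino}tetradecanoic acid | CCCCCCCCCCC[C@@H](N(C)CCCN(C)CCCCN(C)CCCN)CC(=O)O
F9 | step 3 | (8R)-6-oxo-8-undecyl-1,5,9,13-tetraazacycloheptadecane-1,9,13-tricarbaldehyde | CCCCCCCCCCC[C@@H]1CC(=O)NCCCN(C=O)CCCCN(C=O)CCCN1C=O
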